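The synthesis rests on opening the oxolane ring between O1 and the benzylic carbon C2. C2 carries the 3,4,5-trimethoxyphenyl ring, whose para-methoxy oxygen stabilises a planar cation at C2, and the key step exploits this. A catalytic acid ionises both epimers of an acyclic benzylic alcohol to one cation, and the C5 hydroxyl closes the ring. An epimer mixture is thus funnelled into the single 2,3-trans ether under control of C3. The precursor is an unprotected tetraol: phenol, two primary alcohols, epimeric benzylic carbinol. It comes from a Stobbe condensation, one Rh-catalysed asymmetric hydrogenation (sole source of chirality), a trans-selective lactone aldol and LiAlH4 reduction. No protecting group is used.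

Key step: step 6

Remark on locants: oxolane numbering is O1, C2 (aryl), C3 (CH2OH), C4 (benzyl), C5. Lignan locants C7/C8/C9 stand for C2/C3/hydroxymethyl carbon, and C7'/C8'/C9' for benzyl CH2/C4/C5.

Assumption: (R,R)-Et-DuPHOS-Rh is taken to give the (S)-succinate, as the chelate model for itaconate half-esters predicts. Should the sense be opposite, the antipodal ligand is used.

Step 1
Reactants: 1 3-hydroxy-4,5-dimethoxybenzaldehyde; 2 dimethyl succinate
Product: 3 (E)-4-(3-hydroxy-4,5-dimethoxyphenyl)-3-(methoxycarbonyl)but-3-enoic acid
Conditions: LiOMe (3 equiv), MeOH, reflux; then 2 M HCl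
Reagents that add atoms: none
Why: Stobbe condensation: the succinate enolate adds to the aldehyde, the aldolate lactonises onto the distal ester with loss of methoxide and E1cB opening of that lactone gives the (E)-half-ester as its carboxylate, while the phenoxide of 1, being meta to the formyl group, cannot deactivate it by conjugation and merely costs one extra equivalent of base.

Step 2
Reactants: 3 (E)-half-ester
Product: 4 (S)-4-(3-hydroxy-4,5-dimethoxyphenyl)-3-(methoxycarbonyl)butanoic acid
Conditions: [((R,R)-Et-DuPHOS)Rh(cod)]BF4 (0.5 mol %; ligand = 1,2-bis((2R,5R)-2,5-diethylphospholano)benzene), NaOMe (10 mol %), H2 (5 bar), MeOH, rt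
Reagents that add atoms: none
Why: Rh-catalysed asymmetric hydrogenation of a Stobbe-type itaconate half-ester: the carboxylate and the alkene chelate the cationic Rh centre and the C2-symmetric bisphospholane then allows H2 delivery to one alkene face only, which sets the single stereocentre as (S) (future C4 of the oxolane), with phenol, ester and arene untouched.

Step 3
Reactants: 4 (S)-half-ester
Product: 6 (S)-4-(3-hydroxy-4,5-dimethoxybenzyl)dihydrofuran-2(3H)-one, via hydroxy acid 5 (not isolated)
Conditions: KOH (2.0 equiv), EtOH, 0 °C; CaCl2, NaBH4, EtOH, −10 °C to rt; then 3 M HCl, rt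
Reagents that add atoms: none
Why: Chemoselective ester reduction with calcium borohydride: carboxylate and phenoxide are inert as potassium salts, only the methyl ester is reduced, and acidification closes the γ-hydroxy acid 5 to the lactone by acid-catalysed lactonisation without breaking a bond at the stereocentre.

Step 4
Reactants: 6 (S)-lactone; 7 3,4,5-trimethoxybenzaldehyde
Product: 9 (3R,4S)-3-[hydroxy(3,4,5-trimethoxyphenyl)methyl]-4-(3-hydroxy-4,5-dimethoxybenzyl)dihydrofuran-2(3H)-one as a mixture of both carbinol (C7) epimers, via dilithium enolate 8 (not isolated)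
Conditions: LiHMDS (2.2 equiv), THF, −78 °C; then 7, −78 °C; AcOH quench at −78 °C
Reagents that add atoms: none
Why: Lithium enolate aldol addition: the first equivalent of base is spent on the phenol, the second forms the lactone enolate, and the aldehyde approaches the enolate face anti to the C4 benzyl group, which sets C3 trans to it (3R), whereas the carbinol centre is deliberately left as a mixture because step 6 erases it.

Step 5
Reactants: 9 aldol lactone (C7 epimer mixture)
Product: 10 (2S,3S)-2-[hydroxy(3,4,5-trimethoxyphenyl)methyl]-3-(3-hydroxy-4,5-dimethoxybenzyl)butane-1,4-diol as a mixture of both carbinol (C7) epimers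
Conditions: LiAlH4 (4 equiv), THF, 0 °C to rt; aq Rochelle salt work-up (pH about 7)
Reagents that add atoms: none
Why: LiAlH4 reduction of the lactone to the 1,4-diol, which at 0 °C should outrun retro-aldol cleavage of the aluminium alkoxide, changes no stereocentre and, with a near-neutral work-up, leaves the acid-labile benzylic alcohol intact.

Step 6
Reactants: 10 tetraol (C7 epimer mixture)
Product: 12 [(2R,3S,4S)-4-(3-hydroxy-4,5-dimethoxybenzyl)-2-(3,4,5-trimethoxyphenyl)tetrahydrofuran-3-yl]methanol (target), via benzylic cation 11 (not isolated)
Conditions: (±)-CSA (10 mol %), CH2Cl2–MeCN 4:1 (0.01 M), 0 °C to rt, monitored; Et3N quench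
Reagents that add atoms: none
Why: Protonation of the C7 hydroxyl of either epimer of 10 and loss of water give one and the same planar benzylic cation 11, delocalised into the 3,4,5-trimethoxyphenyl ring and onto its para-methoxy oxygen, so the stereochemical information at C7 is erased. The closest known reaction type is the acid-catalysed dehydrative SN1 cycloetherification of electron-rich benzylic alcohols, as used to turn 7-hydroxy-dibenzylbutane-1,4-diols into 7,9'-epoxylignans. The oxolane closes in a 5-exo-trig mode: the C9' primary hydroxyl (future O1) attacks C7 (future C2), whose cationic π-bond to the aryl ipso carbon stays outside the new ring. The new centre C2 is controlled by the adjacent C3 (C8): attack occurs on the face that places the aryl group anti to the C3 hydroxymethyl group, because the other face leads to the all-cis 2,3,4-trisubstituted ring, and since closure is reversible under the acid any cis ether should re-ionise and drain to the 2,3-trans (2R) isomer. The step needs O-capture over C-capture (C2' and C6' of the hydroxydimethoxybenzyl ring could close an aryltetralin irreversibly), C9'-OH over C9-OH, and inertness of the primary alcohols. The five-membered transition state beats the strained oxetane, primary carbinols do not ionise, and catalytic weak acid, high dilution, low temperature and an early Et3N quench should keep the slower Friedel-Crafts path out.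

Compound list
1 | 3-hydroxy-4,5-dimethoxybenzaldehyde | COc1cc(C=O)cc(O)c1OC | starting material
2 | dimethyl succinate | COC(=O)CCC(=O)OC | starting material
3 | (E)-4-(3-hydroxy-4,5-dimethoxyphenyl)-3-(methoxycarbonyl)but-3-enoic acid | COc1cc(/C=C(\CC(=O)O)C(=O)OC)cc(O)c1OC | intermediate
4 | (S)-4-(3-hydroxy-4,5-dimethoxyphenyl)-3-(methoxycarbonyl)butanoic acid | COc1cc(C[C@H](C(=O)OC)CC(=O)O)cc(O)c1OC | intermediate
5 | (S)-4-(3-hydroxy-4,5-dimethoxyphenyl)-3-(hydroxymethyl)butanoic acid (not isolated) | COc1cc(C[C@H](CO)CC(=O)O)cc(O)c1OC | intermediate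
6 | (S)-4-(3-hydroxy-4,5-dimethoxybenzyl)dihydrofuran-2(3H)-one | COc1cc(C[C@@H]2COC(=O)C2)cc(O)c1OC | intermediate
7 | 3,4,5-trimethoxybenzaldehyde | COc1cc(C=O)cc(OC)c1OC | starting material
8 | dilithium phenoxide/lactone enolate of 6 (not isolated) | COc1cc(C[C@@H]2COC([O-])=C2)cc([O-])c1OC.[Li+].[Li+] | intermediate
9 | (3R,4S)-3-[hydroxy(3,4,5-trimethoxyphenyl)methyl]-4-(3-hydroxy-4,5-dimethoxybenzyl)dihydrofuran-2(3H)-one, both carbinol epimers (carbinol centre left undefined) | COc1cc(C[C@@H]2COC(=O)[C@H]2C(O)c2cc(OC)c(OC)c(OC)c2)cc(O)c1OC | intermediate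
10 | (2S,3S)-2-[hydroxy(3,4,5-trimethoxyphenyl)methyl]-3-(3-hydroxy-4,5-dimethoxybenzyl)butane-1,4-diol, both carbinol epimers (carbinol centre left undefined) | COc1cc(C[C@H](CO)[C@@H](CO)C(O)c2cc(OC)c(OC)c(OC)c2)cc(O)c1OC | intermediate
11 | 3,4,5-trimethoxybenzylic cation derived from 10 (not isolated) | COc1cc(C[C@H](CO)[C@@H](CO)[CH+]c2cc(OC)c(OC)c(OC)c2)cc(O)c1OC | intermediate
12 | [(2R,3S,4S)-4-(3-hydroxy-4,5-dimethoxybenzyl)-2-(3,4,5-trimethoxyphenyl)tetrahydrofuran-3-yl]methanol, 2,3-trans-3,4-cis | COc1cc(C[C@@H]2CO[C@@H](c3cc(OC)c(OC)c(OC)c3)[C@@H]2CO)cc(O)c1OC | target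

Total step count: 6. Longest linear sequence: 6 (1 to 12).

Steps most likely to fail

Step 6. The O-closure is reversible. On prolonged acid exposure the cation may be drained irreversibly by Friedel-Crafts attack of the electron-rich phenol ring, a six-membered carbocyclisation.

The fallback keeps the same ring closure but removes the competing nucleophile with a temporary acceptor group.
- From 10, the phenol alone is sulfonylated (TsCl, K2CO3, acetone, rt; aliphatic alcohols do not react under carbonate) to give the aryl tosylate triol F1.
- Its sulfonyloxy-deactivated ring should be a much poorer π-nucleophile, so acid treatment (CSA or p-TsOH, CH2Cl2) can be run to full equilibration and should give the oxolane tosylate F2.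
- Cleavage of the sulfonate with KOH in aqueous MeOH at reflux comes back to 12.

Step 4. The dilithium species may aggregate or precipitate. This could lead to incomplete enolisation, proton return and retro-aldol reversal on quenching.

The fallback removes the acidic proton and sets out from 6.
- BnBr and K2CO3 in DMF give the benzyl ether lactone F3.
- LiHMDS (1.1 equiv) and 7 at −78 °C give the aldol lactone benzyl ether F4 (C7 epimer mixture).
- LiAlH4 gives the triol benzyl ether F5.
- The same acid-catalysed closure gives the oxolane benzyl ether F6.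
- Brief hydrogenolysis (H2, 1 atm, Pd/C, EtOAc, stopped after one equivalent so that the benzylic ring C–O bond is not cleaved) comes back to 12.

Step 2. Facial discrimination may be insufficient, or the catalyst may be slowed by the phenolic substrate. Either would erode the only source of absolute configuration.

The fallback replaces catalysis by classical resolution and sets out from 3.
- H2 and Pd/C in MeOH give the racemic half-ester F7.
- Salt formation with a single enantiomer of 1-phenylethylamine and fractional crystallisation should give the ammonium salt of the (S)-acid F8. Which amine antipode gives the less soluble salt with the (S)-acid has to be found by trial, and both antipodes are available.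
- Dilute HCl releases 4.

Further compounds
F1 | step 6 | aryl tosylate of 10 (phenol O-tosylated, three alcohols free, both carbinol epimers) | COc1cc(C[C@H](CO)[C@@H](CO)C(O)c2cc(OC)c(OC)c(OC)c2)cc(OS(=O)(=O)c2ccc(C)cc2)c1OC
F2 | step 6 | aryl tosylate of 12, (2R,3S,4S) | COc1cc(C[C@@H]2CO[C@@H](c3cc(OC)c(OC)c(OC)c3)[C@@H]2CO)cc(OS(=O)(=O)c2ccc(C)cc2)c1OC
F3 | step 4 | (S)-4-[3-(benzyloxy)-4,5-dimethoxybenzyl]dihydrofuran-2(3H)-one | COc1cc(C[C@@H]2COC(=O)C2)cc(OCc2ccccc2)c1OC
F4 | step 4 | (3R,4S)-4-[3-(benzyloxy)-4,5-dimethoxybenzyl]-3-[hydroxy(3,4,5-trimethoxyphenyl)methyl]dihydrofuran-2(3H)-one, both carbinol epimers | COc1cc(C[C@@H]2COC(=O)[C@H]2C(O)c2cc(OC)c(OC)c(OC)c2)cc(OCc2ccccc2)c1OC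
F5 | step 4 | (2S,3S)-3-[3-(benzyloxy)-4,5-dimethoxybenzyl]-2-[hydroxy(3,4,5-trimethoxyphenyl)methyl]butane-1,4-diol, both carbinol epimers | COc1cc(C[C@H](CO)[C@@H](CO)C(O)c2cc(OC)c(OC)c(OC)c2)cc(OCc2ccccc2)c1OC
F6 | step 4 | benzyl ether of 12, (2R,3S,4S) | COc1cc(C[C@@H]2CO[C@@H](c3cc(OC)c(OC)c(OC)c3)[C@@H]2CO)cc(OCc2ccccc2)c1OC
F7 | step 2 | racemic 4-(3-hydroxy-4,5-dimethoxyphenyl)-3-(methoxycarbonyl)butanoic acid | COc1cc(CC(C(=O)OC)CC(=O)O)cc(O)c1OC
F8 | step 2 | 1-phenylethylammonium salt of (S)-acid 4 (configuration of the amine not encoded in the SMILES) | COc1cc(C[C@H](C(=O)OC)CC(=O)[O-])cc(O)c1OC.CC([NH3+])c1ccccc1
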